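**Assumption:** the target SMILES has no stereocentre and no stereogenic double bond, so the compound is achiral and no enantiomer has to be chosen. The sp3 centres that form in unisolated intermediates are racemic and are lost again.

## Retrosynthetic overview
1. Target ⇒ its 5,7,4',4''-tetra-O-benzyl ether, with global hydrogenolysis as the last step.
2. 3-OH ⇒ epoxidation and isomerisation of the C2=C3 bond of the flavone. Ring C is the only ring built, and it comes from oxidative oxa-Michael cyclisation of a 2'-hydroxychalcone.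
3. Key disconnection: chalcone Cα=Cβ ⇒ Claisen–Schmidt aldol condensation of a 3-(4-benzyloxybenzyl)-2-hydroxy-4,6-bis(benzyloxy)acetophenone with 4-benzyloxybenzaldehyde.
4. Aryl–CH2 bond of that ketone ⇒ Negishi coupling of the 3-iodoacetophenone (2-OH masked as MOM ether) with 4-benzyloxybenzylzinc chloride.
5. Iodide ⇒ iodination ortho to the chelated free OH of 4,6-di-O-benzylphloroacetophenone. That OH becomes O1, so the benzyl group ends at C8 and not C6. Rings A and B and the benzyl arene are bought.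

## Route

**Step 1**
Reactants: 1 2',4',6'-trihydroxyacetophenone (phloroacetophenone)
Product: 2 1-[2,4-bis(benzyloxy)-6-hydroxyphenyl]ethanone
Conditions: BnBr (2.1 equiv), K2CO3 (2.2 equiv), DMF, 25 °C, 16 h
Reagents that add atoms: benzyl bromide, BrCc1ccccc1
Why: In this Williamson ether synthesis the 4-OH and one of the two equivalent ortho OH groups are alkylated, while the remaining ortho OH is hydrogen-bonded to the acetyl carbonyl and stays free when only two equivalents of halide are used.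

**Step 2**
Reactants: 2 1-[2,4-bis(benzyloxy)-6-hydroxyphenyl]ethanone
Product: 3 1-[4,6-bis(benzyloxy)-2-hydroxy-3-iodophenyl]ethanone
Conditions: NIS (1.05 equiv), TFA (10 mol %), MeCN–CH2Cl2, 0 °C to rt, dark
Reagents that add atoms: N-iodosuccinimide, O=C1CCC(=O)N1I
Why: Electrophilic aromatic iodination goes to C3, which is ortho to the free phenol, para to the 6-benzyloxy group and less crowded than C5 between two benzyloxy groups, as is established for the dimethyl ether analogue.

**Step 3**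
Reactants: 3 1-[4,6-bis(benzyloxy)-2-hydroxy-3-iodophenyl]ethanone
Product: 4 1-[4,6-bis(benzyloxy)-3-iodo-2-(methoxymethoxy)phenyl]ethanone
Conditions: NaH (1.2 equiv), DMF, 0 °C; MOMCl (1.5 equiv), 0 °C to rt
Reagents that add atoms: chloromethyl methyl ether, COCCl
Why: O-alkylation of the sodium phenoxide (MOM acetal protection) removes the only acidic proton before the organozinc step, and full deprotonation overcomes the chelation of this OH.

**Step 4**
Reactants: 4 1-[4,6-bis(benzyloxy)-3-iodo-2-(methoxymethoxy)phenyl]ethanone; 5 4-(benzyloxy)benzyl chloride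
Product: 7 1-{4,6-bis(benzyloxy)-3-[4-(benzyloxy)benzyl]-2-(methoxymethoxy)phenyl}ethanone, via 4-(benzyloxy)benzylzinc chloride 6 (not isolated)
Conditions: 5 (1.5 equiv), Zn dust, LiCl, THF, 25 °C; then 4, Pd(OAc)2 (2 mol %), SPhos (4 mol %), THF, 25 to 50 °C
Reagents that add atoms: none
Why: In this Negishi cross-coupling, LiCl-promoted zinc insertion gives a benzylic zinc chloride that tolerates the ketone and the acetal, and the bulky electron-rich biaryl phosphine lets zerovalent palladium insert into and couple the doubly ortho-substituted aryl iodide.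

**Step 5**
Reactants: 7 1-{4,6-bis(benzyloxy)-3-[4-(benzyloxy)benzyl]-2-(methoxymethoxy)phenyl}ethanone
Product: 8 1-{4,6-bis(benzyloxy)-3-[4-(benzyloxy)benzyl]-2-hydroxyphenyl}ethanone
Conditions: conc. HCl (cat.), MeOH–THF, 50 °C, 2 h
Reagents that add atoms: none
Why: Acid-catalysed transacetalisation cleaves the MOM ether ortho to the carbonyl quickly, helped by formation of the chelated phenol, under conditions that leave the benzyl ethers and the diarylmethane untouched.

**Step 6 (key step)**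
Reactants: 8 1-{4,6-bis(benzyloxy)-3-[4-(benzyloxy)benzyl]-2-hydroxyphenyl}ethanone; 9 4-(benzyloxy)benzaldehyde
Product: 11 (E)-1-{4,6-bis(benzyloxy)-3-[4-(benzyloxy)benzyl]-2-hydroxyphenyl}-3-[4-(benzyloxy)phenyl]prop-2-en-1-one, via β-hydroxy ketone aldol adduct 10 (not isolated)
Conditions: KOH (50% aq, excess), EtOH–THF, 25 °C, 48 h
Reagents that add atoms: none
Why: In this Claisen–Schmidt crossed aldol condensation only the methyl ketone can enolise and the aldehyde has no α-hydrogen, so a single adduct forms, and its racemic carbinol centre is lost in the E1cB dehydration to the thermodynamically preferred E-enone.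

**Step 7**
Reactants: 11 (E)-chalcone from step 6
Product: 13 5,7-bis(benzyloxy)-8-[4-(benzyloxy)benzyl]-2-[4-(benzyloxy)phenyl]-4H-chromen-4-one, via flavanone 12 (not isolated)
Conditions: I2 (10 mol %), DMSO, 130 °C, 3 h
Reagents that add atoms: none
Why: In this iodine-catalysed oxidative cyclisation the 2'-OH adds to the enone (intramolecular oxa-Michael), α-iodination and loss of HI dehydrogenate the racemic flavanone, and DMSO reoxidises HI; since the only free OH sits next to the benzyl group, only the 8-substituted flavone can form.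

**Step 8**
Reactants: 13 5,7-bis(benzyloxy)-8-[4-(benzyloxy)benzyl]-2-[4-(benzyloxy)phenyl]-4H-chromen-4-one
Product: 15 5,7-bis(benzyloxy)-8-[4-(benzyloxy)benzyl]-2-[4-(benzyloxy)phenyl]-3-hydroxy-4H-chromen-4-one, via flavone 2,3-epoxide 14 (not isolated)
Conditions: DMDO (acetone solution, 3 equiv in portions), CH2Cl2, 0 °C, 16 h; then p-TsOH·H2O (cat.), CH2Cl2, rt
Reagents that add atoms: dimethyldioxirane, CC1(C)OO1
Why: Neutral dioxirane epoxidation of the enol-ether C2=C3 bond, followed by acid-catalysed opening at C2 and loss of H-3, gives the flavonol, and it runs much faster at 0 °C than oxidation of the benzylic C–H bonds.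

**Step 9**
Reactants: 15 5,7-bis(benzyloxy)-8-[4-(benzyloxy)benzyl]-2-[4-(benzyloxy)phenyl]-3-hydroxy-4H-chromen-4-one
Product: 16 8-C-p-hydroxybenzylkaempferol, 3,5,7-trihydroxy-8-(4-hydroxybenzyl)-2-(4-hydroxyphenyl)-4H-chromen-4-one
Conditions: H2 (1 atm), 10% Pd/C, THF–MeOH (1:1), rt
Reagents that add atoms: none
Why: Catalytic hydrogenolysis cleaves the four benzylic C–O bonds under neutral conditions, whereas the diarylmethane C–C bonds and the conjugated C2=C3 bond of the flavonol are inert at one atmosphere, so no acid-induced benzyl migration or ring-opening isomerisation can occur.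

## Compound list
1 | 2',4',6'-trihydroxyacetophenone | CC(=O)c1c(O)cc(O)cc1O | starting material
2 | 1-[2,4-bis(benzyloxy)-6-hydroxyphenyl]ethanone | CC(=O)c1c(O)cc(OCc2ccccc2)cc1OCc1ccccc1 | intermediate
3 | 1-[4,6-bis(benzyloxy)-2-hydroxy-3-iodophenyl]ethanone | CC(=O)c1c(O)c(I)c(OCc2ccccc2)cc1OCc1ccccc1 | intermediate
4 | 1-[4,6-bis(benzyloxy)-3-iodo-2-(methoxymethoxy)phenyl]ethanone | CC(=O)c1c(OCOC)c(I)c(OCc2ccccc2)cc1OCc1ccccc1 | intermediate
5 | 4-(benzyloxy)benzyl chloride | ClCc1ccc(OCc2ccccc2)cc1 | starting material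
6 | 4-(benzyloxy)benzylzinc chloride (THF solution, not isolated) | Cl[Zn]Cc1ccc(OCc2ccccc2)cc1 | intermediate
7 | 1-{4,6-bis(benzyloxy)-3-[4-(benzyloxy)benzyl]-2-(methoxymethoxy)phenyl}ethanone | CC(=O)c1c(OCOC)c(Cc2ccc(OCc3ccccc3)cc2)c(OCc2ccccc2)cc1OCc1ccccc1 | intermediate
8 | 1-{4,6-bis(benzyloxy)-3-[4-(benzyloxy)benzyl]-2-hydroxyphenyl}ethanone | CC(=O)c1c(O)c(Cc2ccc(OCc3ccccc3)cc2)c(OCc2ccccc2)cc1OCc1ccccc1 | intermediate
9 | 4-(benzyloxy)benzaldehyde | O=Cc1ccc(OCc2ccccc2)cc1 | starting material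
10 | racemic 1-{4,6-bis(benzyloxy)-3-[4-(benzyloxy)benzyl]-2-hydroxyphenyl}-3-[4-(benzyloxy)phenyl]-3-hydroxypropan-1-one (not isolated) | O=C(CC(O)c1ccc(OCc2ccccc2)cc1)c1c(O)c(Cc2ccc(OCc3ccccc3)cc2)c(OCc2ccccc2)cc1OCc1ccccc1 | intermediate
11 | (E)-1-{4,6-bis(benzyloxy)-3-[4-(benzyloxy)benzyl]-2-hydroxyphenyl}-3-[4-(benzyloxy)phenyl]prop-2-en-1-one | O=C(/C=C/c1ccc(OCc2ccccc2)cc1)c1c(O)c(Cc2ccc(OCc3ccccc3)cc2)c(OCc2ccccc2)cc1OCc1ccccc1 | intermediate
12 | racemic 5,7-bis(benzyloxy)-8-[4-(benzyloxy)benzyl]-2-[4-(benzyloxy)phenyl]chroman-4-one (not isolated) | O=C1CC(c2ccc(OCc3ccccc3)cc2)Oc2c(Cc3ccc(OCc4ccccc4)cc3)c(OCc3ccccc3)cc(OCc3ccccc3)c12 | intermediate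
13 | 5,7-bis(benzyloxy)-8-[4-(benzyloxy)benzyl]-2-[4-(benzyloxy)phenyl]-4H-chromen-4-one | O=c1cc(-c2ccc(OCc3ccccc3)cc2)oc2c(Cc3ccc(OCc4ccccc4)cc3)c(OCc3ccccc3)cc(OCc3ccccc3)c12 | intermediate
14 | racemic 2,3-epoxide of 13 (not isolated) | O=C1C2OC2(c2ccc(OCc3ccccc3)cc2)Oc2c(Cc3ccc(OCc4ccccc4)cc3)c(OCc3ccccc3)cc(OCc3ccccc3)c12 | intermediate
15 | 5,7-bis(benzyloxy)-8-[4-(benzyloxy)benzyl]-2-[4-(benzyloxy)phenyl]-3-hydroxy-4H-chromen-4-one | O=c1c(O)c(-c2ccc(OCc3ccccc3)cc2)oc2c(Cc3ccc(OCc4ccccc4)cc3)c(OCc3ccccc3)cc(OCc3ccccc3)c12 | intermediate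
16 | 8-C-p-hydroxybenzylkaempferol (achiral) | O=c1c(O)c(-c2ccc(O)cc2)oc2c(Cc3ccc(O)cc3)c(O)cc(O)c12 | target

## Step count and weak points
Total steps: 9. Longest linear sequence: 9 (from 1 to 16). Compounds 5 and 9 enter as bought.

**Step 4 (Negishi coupling).** The iodide is electron-rich and flanked by two alkoxy groups. Coupling may therefore be slow, and protodeiodination or homocoupling of the zinc reagent may compete. The fallback reverses the polarity of the two partners and sets out from 4. Miyaura borylation (B2pin2, PdCl2(dppf), KOAc, 1,4-dioxane, 90 °C) gives the pinacol boronate 1-[4,6-bis(benzyloxy)-2-(methoxymethoxy)-3-(4,4,5,5-tetramethyl-1,3,2-dioxaborolan-2-yl)phenyl]ethanone F1. This is then joined to benzyl chloride 5, now the electrophile, in a Suzuki–Miyaura coupling (Pd(PPh3)4, K2CO3, THF–H2O, 70 °C). The fallback comes back to the route at 7.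

**Step 7 (I2/DMSO).** HI formed at 130 °C may strip the 5-O-benzyl group, and the hot oxidising medium may attack the diarylmethane CH2. The fallback sets out from 11 and avoids the flavone altogether through an Algar–Flynn–Oyamada oxidation (30% H2O2, NaOH, MeOH–THF, 0 °C to rt). The phenoxide closes ring C while the α-carbon is hydroxylated, giving the racemic trans-dihydroflavonol rac-(2R,3R)-5,7-bis(benzyloxy)-8-[4-(benzyloxy)benzyl]-2-[4-(benzyloxy)phenyl]-3-hydroxychroman-4-one F2. This is dehydrogenated in the same pot. The fallback comes back at 15 and also bypasses step 8. It is only the reserve because 6'-alkoxychalcones can divert partly to aurones.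

**Step 8 (DMDO).** With a slowly reacting flavone, the dioxirane may begin to oxidise benzylic C–H bonds or electron-rich arenes. The fallback sets out from 13 and replaces electrophilic oxygen transfer by carbanion chemistry. LDA (THF, −78 °C) deprotonates C3–H to give the 3-lithioflavone F3. B(OMe)3 followed by AcOH gives the dimethyl flavon-3-ylboronate F4. H2O2 then oxidises the C–B bond. The fallback comes back at 15.

## Further compounds
F1 | step 4 | 1-[4,6-bis(benzyloxy)-2-(methoxymethoxy)-3-(4,4,5,5-tetramethyl-1,3,2-dioxaborolan-2-yl)phenyl]ethanone | CC(=O)c1c(OCOC)c(B2OC(C)(C)C(C)(C)O2)c(OCc2ccccc2)cc1OCc1ccccc1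
F2 | step 7 | rac-(2R,3R)-5,7-bis(benzyloxy)-8-[4-(benzyloxy)benzyl]-2-[4-(benzyloxy)phenyl]-3-hydroxychroman-4-one (trans, racemic, one enantiomer drawn) | O=C1[C@H](O)[C@@H](c2ccc(OCc3ccccc3)cc2)Oc2c(Cc3ccc(OCc4ccccc4)cc3)c(OCc3ccccc3)cc(OCc3ccccc3)c12
F3 | step 8 | 3-lithio-5,7-bis(benzyloxy)-8-[4-(benzyloxy)benzyl]-2-[4-(benzyloxy)phenyl]-4H-chromen-4-one | [Li]c1c(-c2ccc(OCc3ccccc3)cc2)oc2c(Cc3ccc(OCc4ccccc4)cc3)c(OCc3ccccc3)cc(OCc3ccccc3)c2c1=O
F4 | step 8 | dimethyl {5,7-bis(benzyloxy)-8-[4-(benzyloxy)benzyl]-2-[4-(benzyloxy)phenyl]-4-oxo-4H-chromen-3-yl}boronate | COB(OC)c1c(-c2ccc(OCc3ccccc3)cc2)oc2c(Cc3ccc(OCc4ccccc4)cc3)c(OCc3ccccc3)cc(OCc3ccccc3)c2c1=O
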